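The nucleophile is charged at 0.0400 M against 0.050 M of solid electrophile, so it is the limiting reagent of this flask.

| flask | solid electrophile | nucleophile | remark | time |
|---|---|---|---|---|
| alder | 0.034 M | 0.040 M | run made earlier |  |
| elm | 0.075 M | 0.040 M | run made earlier |  |
| ash | 0.050 M | 0.020 M | run made earlier |  |
| flask | 0.050 M | 0.0400 M |  | 6.0 h |

- alder (time / h: solid electrophile / %, target / %): 0.667: 0.2, 70.4; 1.50: 0.4, 82.7; 3.00: 0, 90.8; 5.00: 0, 94.6
- elm (time / h: solid electrophile / %, target / %): 1.33: 0, 49.5; 2.50: 0.3, 53.0; 4.00: 0.2, 53.0; 5.00: 0, 53.3
- ash (time / h: solid electrophile / %, target / %): 0.667: 0.6, 31.0; 1.50: 0, 37.6; 3.00: 0.6, 39.5; 5.00: 0, 40.3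

(standard deviation of a reading: 0.5 percentage points)

- amounts and yields of acid set free count crystals too
- given per volume of solution although it is solid: crystals, solid electrophile
- candidate steps: nucleophile + acid set free <-> protonated nucleophile; electrophile + nucleophile -> acid set free + target; solid electrophile <-> electrophile; electrophile -> decomposition product; crystals <-> acid set free
- at the start none of the solid electrophile is in solution
- what has only dissolved of solid electrophile counts as not reacted
- the earlier runs do not show how much of nucleophile is bound; that part of a forecast is a guess

- part of the solid electrophile that has reacted (what has only dissolved counts as not reacted) at 6.0 h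
- share of the unused nucleophile that is free and not bound as protonated nucleophile, at 6.0 h

Take the main step first. Electrophile and nucleophile give target and acid set free one to one, so the target ceiling of this flask is 80.0%: nucleophile charged over solid electrophile charged, where the nucleophile is the smaller charge. The runs test this. The ceilings of elm and ash are 53.3% and 40.0%, and their last readings of target are 53.3% and 40.3%, within the scatter.

Next add the binding of acid set free to nucleophile. It can hold nucleophile back for a while, but elm and ash still read at their ceilings, so in those runs bound nucleophile returns, presumably as crystals take up the acid. The binding may leave a slow tail. Alder has the charges nearest to equal, and at 5.00 h its target reads 0.00184 M short of its solid electrophile charge. Taken as a rough guide, the same shortfall puts target in this flask near 76.3%, under the ceiling of 80.0%; that is the reckoning made here.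

Then comes the rest. Solid electrophile reads near zero at each sampling of the earlier runs, so these readings show no delay from dissolving. Decomposition product counts as reacted on top of target, and the readings give no separate figure for it. How much unused nucleophile is bound, the runs do not show.

The forecast gives 80% reacted (76% to 88%), with decomposition counted, and a free share of 50% (20% to 85%): “The free share is only a guess from the k decline, about half.”

The flask gives 80.0% reacted and a free share of 7.63%, which is 42 percentage points under the forecast.

    nucleophile + acid set free ⇌ protonated nucleophile, settled at all times (K = 11000 M⁻¹)
    electrophile + nucleophile → acid set free + target (k = 0.160 M⁻¹ s⁻¹)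
    solid electrophile ⇌ electrophile, rate k3*(cs3 - [electrophile]) while solid is left; crystals form when [electrophile] > cs3 (solubility = 38.0 mM, k = 0.0100 s⁻¹)
    electrophile → decomposition product (k = 2.00 × 10⁻⁶ s⁻¹)
    crystals ⇌ acid set free, rate k5*(cs5 - [acid set free]) while solid is left; crystals form when [acid set free] > cs5 (solubility = 1.10 mM, k = 0.260 s⁻¹)

At 6.00 h the target of the flask stands at 78.8% against the ceiling of 80.0%, with 1.21% of decomposition product beside it, while acid set free holds 0.00110 M and protonated nucleophile 5.42 × 10⁻⁴ M. A neighbouring flask, the same but with 0.016 M of nucleophile, has a ceiling of 32.0%. At 6.00 h its target reaches 32.0%, its electrophile holds 65.1%, its decomposition product stands at 2.92%, and 34.9% has reacted.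

(The data stem from a simulated flask for an exercise; the scatter is artificial.)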